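Noon was charged with more starting material than autumn, on the same partner and at the same temperature. From these two runs I had to rank four flasks by the share of target in target plus over-reaction product.

| flask | starting material | partner | temperature | remark | time |
|---|---|---|---|---|---|
| autumn | 0.015 M | 0.015 M | 80 °C | run made earlier |  |
| noon | 0.020 M | 0.015 M | 80 °C | run made earlier |  |
| grey | 0.010 M | 0.0150 M | 80 °C |  | 5.0 d |
| violet | 0.010 M | 0.0600 M | 100 °C |  | 5.0 d |
| amber | 0.010 M | 0.0600 M | 80 °C |  | 5.0 d |
| red | 0.010 M | 0.0150 M | 100 °C |  | 5.0 d |

| run | time / h | target / % | over-reaction product / % |
|---|---|---|---|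
| autumn | 3.00 | 0 | 0.3 |
| autumn | 8.00 | 0.8 | 0 |
| autumn | 15.0 | 2.0 | 0 |
| autumn | 25.0 | 3.4 | 0.4 |
| noon | 3.00 | 0 | 0.2 |
| noon | 8.00 | 1.0 | 0 |
| noon | 15.0 | 1.6 | 0 |
| noon | 25.0 | 2.3 | 0.3 |

(scatter of a reading: 0.3 percentage points)

- the numbers in the tables scatter with a standard deviation of 0.3 percentage points
- steps under discussion: starting material + partner -> intermediate A; partner + intermediate A <-> intermediate B; intermediate B -> target; intermediate B <-> intermediate C; partner + target -> over-reaction product
- the earlier runs do not show what temperature does; that part of a forecast is a guess

- ranking by share of target in all that became target or over-reaction product, from high to low, at 5.0 d (grey / violet / amber / red)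
- the share of target in all that became target or over-reaction product of the flask you put first, at 5.0 d
- the share of target in all that became target or over-reaction product of the flask you put last, at 5.0 d

The puzzle stood at the last reading: noon held 0.460 mM of target and autumn 0.510 mM, equal within the scatter, so the extra charge bought no visible target. I cleared this by counting partner. Starting material takes one partner to become intermediate A, intermediate A takes a second on the way to target, and target takes a third to become over-reaction product. More charge therefore makes more intermediate A but leaves less partner, and the second step runs on the product of the two.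

The count gave my rule. The partner floor F is the partner charge less 3 times the starting material charge, the partner left if every starting material ended as over-reaction product: 0.0300 M for amber and violet, −0.0150 M for grey and red. A negative F means the charge cannot pay for that end, so attack can stop with target standing. Attack on target is pseudo-first-order, with a time constant inverse to the partner of the moment. Grey's partner falls from its charge towards zero, while amber's cannot fall below F, which is twice grey's charge, so at their common temperature amber's weakest attack is stronger than grey's strongest. I put grey and red above amber, and hotter violet last; violet's place and the order of grey and red were guesses at what temperature does.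

The forecast gave grey > red > amber > violet, from 90% down to 12%, holding that “excess partner forms target quickly and keeps attacking it”.

The flasks gave red > grey > amber > violet: red 73.9%, grey 69.3%, amber 2.14%, violet 0%.

    starting material + partner → intermediate A (k = 0.00340 M⁻¹ s⁻¹, Ea = 87.0 kJ mol⁻¹)
    partner + intermediate A ⇌ intermediate B (K = 64.0 M⁻¹, k = 5.60 × 10⁻⁴ M⁻¹ s⁻¹, Ea = 86.0 kJ mol⁻¹, ΔH = −1.00 kJ mol⁻¹)
    intermediate B → target (k = 2.70 × 10⁻⁵ s⁻¹, Ea = 123 kJ mol⁻¹)
    intermediate B ⇌ intermediate C (K = 2.30, k = 8.40 × 10⁻⁵ s⁻¹, Ea = 100 kJ mol⁻¹, ΔH = 19.0 kJ mol⁻¹)
    partner + target → over-reaction product (k = 0.00100 M⁻¹ s⁻¹, Ea = 65.0 kJ mol⁻¹)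
    (constants at 80 °C)

Violet kept 50% of its partner, and F is 50.0% of that charge, with over-reaction product at >99.9%. The neighbouring flask was violet with 0.040 M of starting material. Its floor is −0.0600 M, negative like grey's, so I reckoned that attack could stop with target standing. At 5.00 d it held 0% of its partner and, of the starting material charged, intermediate A 57.3%, target 33.7% and over-reaction product 8.45%, a target share of 80.0%.

The data stem from a simulated flask with made-up constants; scatter was added.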